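**Plan**
- The target, 2,3,5,6-tetrabromo-1H-indole, is achiral and has no stereocentre, so no stereochemical control is needed.
- The retrosynthesis first cuts C2–Br and C3–Br (electrophilic bromination of the pyrrole ring), then cuts C5–Br and C6–Br together. This leads back to an N-Boc 5,6-indolyne and its 5-triflyloxy-6-trimethylsilyl precursor, whose C6–Si bond is traced to the C6–Br of 6-bromo-5-methoxy-1H-indole.
- Enabling feature: C5 and C6 are neighbouring carbons of the benzenoid ring and carry the same atom (Br), a vicinal pattern that direct bromination of indole does not deliver. A C5≡C6 aryne can accept both bromines, and with identical addends it does not matter which end reacts first.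
- Forward: no ring is built, because the indole bicycle is bought intact. O-Demethylation, O-silylation, Br–Li exchange with retro-Brook shift, O-triflation and N-Boc protection give the aryne precursor; aryne dibromination, Boc removal and C3/C2 bromination finish the route.

Key step: step 6

Remark: 6-bromo-5-methoxy-1H-indole is assumed to be purchasable; reagents that deliver non-hydrogen atoms to a product are numbered as starting materials.

Step 1
Reactants: 1 6-bromo-5-methoxy-1H-indole
Product: 2 6-bromo-1H-indol-5-ol
Conditions: BBr3 (3 equiv), CH2Cl2, −78 °C → 0 °C; then ice/H2O; product kept under argon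
Reagents that add atoms: none
Why: Lewis-acid cleavage of an aryl methyl ether (BBr3 O-demethylation), in which boron binds the methoxy oxygen and bromide removes the methyl group by SN2, conditions that an unprotected, bromine-deactivated indole should tolerate at low temperature.

Step 2
Reactants: 2 6-bromo-1H-indol-5-ol; 3 hexamethyldisilazane
Product: 4 6-bromo-5-(trimethylsilyloxy)-1H-indole
Conditions: HN(SiMe3)2 (1.0 equiv), THF, 65 °C; volatiles removed, used crude
Reagents that add atoms: hexamethyldisilazane, C[Si](C)(C)N[Si](C)(C)C
Why: O-silylation of a phenol with a silazane, which should be selective because the phenol is far more acidic than the indole N–H and the only by-product is NH3.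

Step 3
Reactants: 4 6-bromo-5-(trimethylsilyloxy)-1H-indole
Product: 6 6-(trimethylsilyl)-1H-indol-5-ol, via lithium potassium 6-(trimethylsilyl)indol-1-ide-5-olate 5 (not isolated)
Conditions: KH (1.1 equiv), THF, 0 °C; t-BuLi (2.2 equiv), −78 °C → −40 °C; sat. aq. NH4Cl
Reagents that add atoms: none
Why: Bromine–lithium exchange followed by retro-Brook (1,3 O→C silyl) rearrangement, in which prior N–H removal by KH reserves t-BuLi for exchange at C6–Br and the C6 aryllithium takes the silyl group from the neighbouring oxygen because a phenoxide is far more stable than an aryl anion.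

Step 4
Reactants: 6 6-(trimethylsilyl)-1H-indol-5-ol; 7 N-phenylbis(trifluoromethanesulfonimide)
Product: 8 6-(trimethylsilyl)-1H-indol-5-yl trifluoromethanesulfonate
Conditions: PhNTf2 (1.1 equiv), DBU (1.2 equiv), MeCN, 0 °C → rt
Reagents that add atoms: N-phenylbis(trifluoromethanesulfonimide), O=S(=O)(N(c1ccccc1)S(=O)(=O)C(F)(F)F)C(F)(F)F
Why: Selective O-sulfonylation (triflation of a phenoxide with a mild triflyl donor), since DBU ionises only the phenol and the much less acidic indole N–H should stay untouched.

Step 5
Reactants: 8 6-(trimethylsilyl)-1H-indol-5-yl trifluoromethanesulfonate; 9 di-tert-butyl dicarbonate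
Product: 10 tert-butyl 5-(trifluoromethylsulfonyloxy)-6-(trimethylsilyl)indole-1-carboxylate
Conditions: Boc2O (1.2 equiv), DMAP (0.1 equiv), MeCN, rt
Reagents that add atoms: di-tert-butyl dicarbonate, CC(C)(C)OC(=O)OC(=O)OC(C)(C)C
Why: DMAP-catalysed N-acylation (Boc protection of an indole N–H) under fluoride-free conditions that leave the silyl triflate intact, the carbamate being needed to stop N-arylation by the aryne and N–H deprotonation by fluoride in the next step.

Step 6
Reactants: 10 tert-butyl 5-(trifluoromethylsulfonyloxy)-6-(trimethylsilyl)indole-1-carboxylate; 11 1,2-dibromo-1,1,2,2-tetrachloroethane; 12 tetrabutylammonium bromide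
Product: 14 tert-butyl 5,6-dibromoindole-1-carboxylate, via tert-butyl 5,6-didehydroindole-1-carboxylate 13 (not isolated)
Conditions: CsF (3 equiv), Bu4NBr (2 equiv), BrCCl2CCl2Br (3 equiv), MeCN, 0 °C → rt, dark
Reagents that add atoms: 1,2-dibromo-1,1,2,2-tetrachloroethane, BrC(Cl)(Cl)C(Cl)(Cl)Br; tetrabutylammonium bromide, CCCC[N+](CCCC)(CCCC)CCCC.[Br-]
Why: Proposed new method: fluoride attacks silicon of 10 and triflate leaves the neighbouring carbon to give the C5≡C6 indolyne 13, bromide from 12 adds to one end of the strained bond, and the resulting 2-bromoaryl anion takes Br+ from 11 by halophilic attack, which releases Cl2C=CCl2 and returns bromide, so that C5–Br and C6–Br form in one operation with 11 as the net source of both bromines. The closest known reactions are the insertion of arynes from o-silylaryl triflates into the I–I bond of I2 (vicinal diiodination), aryne three-component halo-functionalisations in which the aryl anion formed by nucleophile addition is quenched by a halophilic halogen donor, and fluoride generation of N-protected 5,6-indolynes; a vicinal dibromination of an indolyne has not been shown. No ring is closed and no stereocentre is formed. Regioselectivity, which aryne distortion normally dictates, is irrelevant because the same atom ends up on both carbons whichever end bromide attacks. The step needs chemoselective capture of the aryne by bromide ahead of fluoride, and of the aryl anion by Br+ ahead of protonation by MeCN or addition to a second aryne; the low solubility of CsF keeps fluoride scarce while soluble 12 and excess 11 are present in high concentration. Delivering Br2 as a nucleophilic half and a halophilic half avoids free electrophilic bromine, so neither the C2=C3 bond of the Boc-deactivated pyrrole ring nor the C6–Si bond of unreacted 10 should be brominated.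

Step 7
Reactants: 14 tert-butyl 5,6-dibromoindole-1-carboxylate
Product: 15 5,6-dibromo-1H-indole
Conditions: K2CO3 (0.3 equiv), MeOH/THF, rt → 40 °C
Reagents that add atoms: none
Why: Base-catalysed methanolysis of an N-acyl indole (carbamate transesterification), in which methoxide attacks the Boc carbonyl because the indolide is a good leaving group, so the group should come off without acid and without touching the aryl bromides.

Step 8
Reactants: 15 5,6-dibromo-1H-indole; 16 N-bromosuccinimide
Product: 18 2,3,5,6-tetrabromo-1H-indole, via 3,5,6-tribromo-1H-indole 17 (not isolated)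
Conditions: NBS (2.05 equiv), anhydrous THF, −78 °C → rt, dark
Reagents that add atoms: N-bromosuccinimide, O=C1CCC(=O)N1Br
Why: Electrophilic aromatic bromination of the pyrrole ring, in which the first equivalent should substitute the most nucleophilic position C3 to give 17 and the second should brominate the remaining enamine carbon C2 (directly or by attack at C3 followed by a 1,2-bromine shift), while the dibrominated benzenoid ring is too deactivated to react.

**Compound list**
1 | 6-bromo-5-methoxy-1H-indole | COc1cc2cc[nH]c2cc1Br | starting material
2 | 6-bromo-1H-indol-5-ol | Oc1cc2cc[nH]c2cc1Br | intermediate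
3 | hexamethyldisilazane | C[Si](C)(C)N[Si](C)(C)C | starting material
4 | 6-bromo-5-(trimethylsilyloxy)-1H-indole | C[Si](C)(C)Oc1cc2cc[nH]c2cc1Br | intermediate
5 | lithium potassium 6-(trimethylsilyl)indol-1-ide-5-olate | [Li+].[K+].C[Si](C)(C)c1cc2[n-]ccc2cc1[O-] | intermediate
6 | 6-(trimethylsilyl)-1H-indol-5-ol | C[Si](C)(C)c1cc2[nH]ccc2cc1O | intermediate
7 | N-phenylbis(trifluoromethanesulfonimide) | O=S(=O)(N(c1ccccc1)S(=O)(=O)C(F)(F)F)C(F)(F)F | starting material
8 | 6-(trimethylsilyl)-1H-indol-5-yl trifluoromethanesulfonate | C[Si](C)(C)c1cc2[nH]ccc2cc1OS(=O)(=O)C(F)(F)F | intermediate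
9 | di-tert-butyl dicarbonate | CC(C)(C)OC(=O)OC(=O)OC(C)(C)C | starting material
10 | tert-butyl 5-(trifluoromethylsulfonyloxy)-6-(trimethylsilyl)indole-1-carboxylate | CC(C)(C)OC(=O)n1ccc2cc(OS(=O)(=O)C(F)(F)F)c([Si](C)(C)C)cc21 | intermediate
11 | 1,2-dibromo-1,1,2,2-tetrachloroethane | BrC(Cl)(Cl)C(Cl)(Cl)Br | starting material
12 | tetrabutylammonium bromide | CCCC[N+](CCCC)(CCCC)CCCC.[Br-] | starting material
13 | tert-butyl 5,6-didehydroindole-1-carboxylate (N-Boc-5,6-indolyne) | CC(C)(C)OC(=O)N1C=CC2=CC#CC=C12 | intermediate
14 | tert-butyl 5,6-dibromoindole-1-carboxylate | CC(C)(C)OC(=O)n1ccc2cc(Br)c(Br)cc21 | intermediate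
15 | 5,6-dibromo-1H-indole | Brc1cc2cc[nH]c2cc1Br | intermediate
16 | N-bromosuccinimide | O=C1CCC(=O)N1Br | starting material
17 | 3,5,6-tribromo-1H-indole | Brc1c[nH]c2cc(Br)c(Br)cc12 | intermediate
18 | 2,3,5,6-tetrabromo-1H-indole | Brc1cc2[nH]c(Br)c(Br)c2cc1Br | target

**Step count**
Total: 8 steps. Longest linear sequence: 8 steps (1 → 2 → 4 → 6 → 8 → 10 → 14 → 15 → 18).

**Steps most likely to fail**

Step 6 (aryne dibromination). Several processes could divert the aryne: irreversible capture by fluoride instead of bromide, loss of bromide from the 2-bromoaryl anion before bromine transfer, protonation of that anion by the solvent, or premature loss of the Boc group under fluoride. The fallback sets out from 10 and uses known chemistry. Palladium-catalysed insertion of the aryne into the Sn–Sn bond of hexamethylditin (Me3SnSnMe3, Pd(OAc)2, tert-octyl isocyanide, KF, 18-crown-6, THF, rt) should give tert-butyl 5,6-bis(trimethylstannyl)indole-1-carboxylate F1. Double ipso-bromodestannylation with Br2 (2.0 equiv, CH2Cl2, −78 °C), which is much faster than bromination of the N-Boc pyrrole ring at that temperature, then rejoins the route at 14.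

Step 3 (exchange and retro-Brook shift on the N-metalated indole). The exchange may be incomplete on the electron-rich indolide, the C6 aryllithium may be protonated before the silyl group migrates, or silyl groups may scramble between molecules. The fallback sets out from 4 and masks nitrogen as a carbamate instead of as an anion. Boc2O with catalytic DMAP in MeCN should give tert-butyl 6-bromo-5-(trimethylsilyloxy)indole-1-carboxylate F2. Treatment with t-BuLi (2.1 equiv, THF, −100 °C) then triggers exchange and silyl migration, with exchange expected to outrun both C2 deprotonation and attack on the carbamate. The lithium phenoxide is triflated in the same flask with Tf2O at −78 °C, so the route is rejoined at 10 and compounds 6 and 8 are bypassed.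

Step 8 (double bromination of the pyrrole ring). Over-bromination at nitrogen or on the benzenoid ring, oxidation to oxindole-type products by adventitious water, or decomposition of the light- and acid-sensitive N–H bromoindole during a slow second bromination could lower the outcome. The fallback sets out from 14 and installs C2–Br by directed metalation rather than electrophilic substitution. Boc-directed C2 lithiation (LiN(iPr)2, THF, −78 °C) and quenching with BrCCl2CCl2Br should give tert-butyl 2,5,6-tribromoindole-1-carboxylate F3. Methanolysis with K2CO3 in MeOH should give 2,5,6-tribromo-1H-indole F4. A single, fast C3 bromination with NBS (1.0 equiv, THF, 0 °C) then rejoins the route at 18.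

**Further compounds**
F1 | step 6 | tert-butyl 5,6-bis(trimethylstannyl)indole-1-carboxylate | CC(C)(C)OC(=O)n1ccc2cc([Sn](C)(C)C)c([Sn](C)(C)C)cc21
F2 | step 3 | tert-butyl 6-bromo-5-(trimethylsilyloxy)indole-1-carboxylate | CC(C)(C)OC(=O)n1ccc2cc(O[Si](C)(C)C)c(Br)cc21
F3 | step 8 | tert-butyl 2,5,6-tribromoindole-1-carboxylate | CC(C)(C)OC(=O)n1c(Br)cc2cc(Br)c(Br)cc21
F4 | step 8 | 2,5,6-tribromo-1H-indole | Brc1cc2cc(Br)c(Br)cc2[nH]1
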